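Numbering used throughout (eunicellane): ring A = C1, C10, C11 (Me, OH), C12, C13, C14 (isopropyl), cis-fused to the ten-membered ring C1–C10, which carries (Z)-C2=C3 (methyl on C3), C6–OAc, C7=C19H2 and C9–OAc.
Retrosynthesis: after removal of the acetates and silyl groups, the ten-membered ring is cut at C7–C8 by a nickel-catalysed reductive alkyne–epoxide macrocyclisation. This is possible because C7 is a ring sp2 carbon bearing only the exocyclic CH2 (an alkyne carbon in the precursor) and C8 is a CH2 next to the C9 carbinol (the terminal carbon of a C8–C9 epoxide). The 1,4-dioxygenated C6–C9 unit makes C7 and C8 carbons of like polarity, joined here under reduction.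
Further cuts: C3–C4 (B-alkyl Suzuki–Miyaura) into ring-A vinyl iodide 13 and enyne 20; C2=C3 (Stork–Zhao olefination); the C8–C9 epoxide back to an iodolactone formed from a C10 vinyl group and the C2 acid; C2 and C9 back to the two carbons of a ketene added across C1=C10 of α-phellandrene and separated by Baeyer–Villiger oxidation.
Forward: ring A is bought as the terpene; a cyclobutanone and two lactones serve as temporary rings; the C4–C7 chain is joined at C3; the ten-membered ring is closed at C7–C8, followed only by desilylation and acetylation.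
Stereochemistry: C14 from (R)-α-phellandrene; C1 and C10 (cis, anti to isopropyl) from the [2+2] cycloaddition; C11 by hydration on the convex face; C9 by iodolactonisation, carried through the epoxide; C6 from a lipase resolution; (Z)-C2=C3 from the iodo-olefination and a stereoretentive coupling.

Key step: step 15

Assumption: commercial (R)-(−)-α-phellandrene is taken as enantiomerically pure, and the acetal carbon (future C9) of 4 to 8 is an epimer mixture that converges at 9.

Step 1
Reactants: 1 (R)-(−)-α-phellandrene; 2 methoxyacetyl chloride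
Product: 4 8-methoxy-2-methyl-5-(propan-2-yl)bicyclo[4.2.0]oct-2-en-7-one (cis-fused; four-membered ring anti to isopropyl), via methoxyketene 3 (not isolated)
Conditions: Et3N, hexane, reflux, slow addition of 2
Reagents that add atoms: none
Why: Ketene–alkene [2+2] cycloaddition, in which the ketene adds to the less substituted C1=C10 alkene of the diene on the face away from the isopropyl group, its carbonyl carbon bonding to the diene terminus C1 and its methoxy carbon to C10, which sets the cis C1/C10 relationship anti to C14.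

Step 2
Reactants: 4 cyclobutanone
Product: 5 3-methoxy-4-methyl-7-(propan-2-yl)-3a,6,7,7a-tetrahydro-2-benzofuran-1(3H)-one (cis-fused; lactone carbonyl = C2; acetal carbon = C9)
Conditions: 30% aq. H2O2, AcOH, 0 °C
Reagents that add atoms: hydrogen peroxide, OO
Why: Baeyer–Villiger oxidation, in which the strained cyclobutanone should react faster than the trisubstituted alkene is epoxidised and the oxygen-bearing carbon C9 migrates with retention, so that C2 becomes a lactone carbonyl and C9 an acetal carbon.

Step 3
Reactants: 5 unsaturated methoxy lactone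
Product: 6 4-hydroxy-3-methoxy-4-methyl-7-(propan-2-yl)hexahydro-2-benzofuran-1(3H)-one (C11–OH cis to H10)
Conditions: Co(acac)2 (cat.), PhSiH3, O2 (1 atm), THF/i-PrOH, rt
Reagents that add atoms: dioxygen, O=O
Why: Mukaiyama hydration (hydrogen-atom transfer to C12, then capture of the tertiary C11 radical by oxygen), which puts the oxygen on C11 and should trap the radical on the convex face of the cis-fused bicycle, anti to the C10–C9 bond.

Step 4
Reactants: 6 tertiary alcohol
Product: 7 C11 tert-butyldimethylsilyl ether of 6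
Conditions: TBSOTf, 2,6-lutidine, CH2Cl2, 0 °C to rt
Reagents that add atoms: tert-butyldimethylsilyl trifluoromethanesulfonate, CC(C)(C)[Si](C)(C)OS(=O)(=O)C(F)(F)F
Why: Silylation of a hindered tertiary alcohol with a silyl triflate, which blocks retro-aldol cleavage and β-elimination once C9 is an aldehyde β to C11 and is removed in step 16.

Step 5
Reactants: 7 methoxy lactone
Product: 8 4-[(tert-butyldimethylsilyl)oxy]-3-hydroxy-4-methyl-7-(propan-2-yl)hexahydro-2-benzofuran-1(3H)-one (ring-closed form of the C9 aldehyde / C2 acid)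
Conditions: 1 M aq. HCl, THF, rt to 40 °C
Reagents that add atoms: water, O
Why: Acid hydrolysis of the acylal-type mixed acetal to the hydroxylactone, in which the cis C1/C10 relationship stays locked in a ring and the tertiary silyl ether should survive dilute acid.

Step 6
Reactants: 8 hydroxylactone
Product: 9 3-[(tert-butyldimethylsilyl)oxy]-2-ethenyl-3-methyl-6-(propan-2-yl)cyclohexane-1-carboxylic acid (vinyl and CO2H cis)
Conditions: Ph3PCH3Br, KOt-Bu, THF, 0 °C to rt; then aq. NaH2PO4
Reagents that add atoms: methyltriphenylphosphonium bromide, C[P+](c1ccccc1)(c1ccccc1)c1ccccc1.[Br-]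
Why: Wittig methylenation of the aldehyde–carboxylate that forms from the lactol on deprotonation, where the ylide should add to the aldehyde faster than the hindered C10–H is removed, so the cis configuration is kept.

Step 7
Reactants: 9 vinyl acid
Product: 10 4-[(tert-butyldimethylsilyl)oxy]-3-(iodomethyl)-4-methyl-7-(propan-2-yl)hexahydro-2-benzofuran-1(3H)-one (CH2I cis to H10, on the convex face)
Conditions: I2, NaHCO3, MeCN, 0 °C, dark
Reagents that add atoms: iodine, [I][I]
Why: Iodolactonisation (5-exo attack of the C2 carboxylate on the iodonium ion of the C9=C8 vinyl group), which should place the CH2I group on the convex face of the cis-fused γ-lactone, away from C11 and its substituents, and so sets C9 with its oxygen and puts a leaving group on C8.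

Step 8
Reactants: 10 iodolactone
Product: 11 methyl 3-[(tert-butyldimethylsilyl)oxy]-3-methyl-2-[(2S)-oxiran-2-yl]-6-(propan-2-yl)cyclohexane-1-carboxylate
Conditions: K2CO3, MeOH, 0 °C to rt
Reagents that add atoms: methanol, CO
Why: Methanolysis of the lactone frees the C9 alkoxide, which displaces the neighbouring iodide (3-exo-tet) to give the terminal epoxide with retention at C9 and makes the lactone opening irreversible.

Step 9
Reactants: 11 epoxy ester
Product: 12 3-[(tert-butyldimethylsilyl)oxy]-3-methyl-2-[(2S)-oxiran-2-yl]-6-(propan-2-yl)cyclohexane-1-carbaldehyde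
Conditions: i-Bu2AlH (1.1 equiv), CH2Cl2, −78 °C; MeOH, aq. Rochelle salt
Reagents that add atoms: none
Why: Partial reduction of the α-branched methyl ester should stop at the tetrahedral aluminium hemiacetal at −78 °C, which gives the aldehyde on work-up, with the epoxide and silyl ether inert.

Step 10
Reactants: 12 aldehyde
Product: 13 tert-butyl{[3-[(1Z)-2-iodoprop-1-en-1-yl]-1-methyl-2-[(2S)-oxiran-2-yl]-4-(propan-2-yl)cyclohexyl]oxy}dimethylsilane
Conditions: EtPPh3I, n-BuLi, THF, 0 °C; I2, −78 °C; NaN(SiMe3)2, −20 °C; then 12, −78 to −20 °C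
Reagents that add atoms: ethyltriphenylphosphonium iodide, CC[P+](c1ccccc1)(c1ccccc1)c1ccccc1.[I-]; iodine, [I][I]
Why: Stork–Zhao olefination, in which the α-iodo ylide should give the (Z)-2-iodoalkene from an α-branched aldehyde, with iodine cis to C1 and the methyl group trans to C1 as in the target.

Step 11
Reactants: 14 ethynyl(trimethyl)silane; 15 acrolein
Product: 18 rac-5-(trimethylsilyl)pent-1-en-4-yn-3-yl acetate, via lithium (trimethylsilyl)acetylide 16 (not isolated), via lithium 5-(trimethylsilyl)pent-1-en-4-yn-3-olate 17 (not isolated)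
Conditions: n-BuLi, THF, −78 °C; acrolein, −78 °C; then Ac2O, −78 °C to rt
Reagents that add atoms: acetic anhydride, CC(=O)OC(C)=O
Why: 1,2-Addition of the lithium acetylide to the enal at low temperature, followed by O-acetylation of the alkoxide in the same flask, gives the racemic ester for the enzymatic resolution.

Step 12
Reactants: 18 racemic acetate
Product: 19 (3R)-5-(trimethylsilyl)pent-1-en-4-yn-3-ol
Conditions: lipase from Burkholderia cepacia (triacylglycerol lipase, a serine hydrolase), phosphate buffer pH 7, acetone (cosolvent), 30 °C, stopped near half conversion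
Reagents that add atoms: none
Why: Kinetic resolution by enzymatic ester hydrolysis, in which the Kazlauskas rule (vinyl as medium group, silylethynyl as large group) predicts that the (R)-acetate is hydrolysed while the (S)-enantiomer of 18 is left as the ester and separated, which sets C6.

Step 13
Reactants: 19 (R)-alcohol
Product: 20 (3R)-3-[(tert-butyldimethylsilyl)oxy]-5-(trimethylsilyl)pent-1-en-4-yne
Conditions: TBSCl, imidazole, DMF, rt
Reagents that add atoms: tert-butyldimethylsilyl chloride, CC(C)(C)[Si](C)(C)Cl
Why: Standard silylation of a secondary alcohol, giving an ether that survives the coupling and the nickel step.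

Step 14
Reactants: 20 silyl ether enyne; 13 vinyl iodide
Product: 22 seco epoxy enyne (ring A of 13 carrying at C1 the (1Z,5R)-5-[(tert-butyldimethylsilyl)oxy]-2-methyl-7-(trimethylsilyl)hept-1-en-6-yn-1-yl chain), via B-alkyl-9-BBN 21 (not isolated)
Conditions: 20, 9-BBN, THF, 0 °C to rt; then 13, Pd(dppf)Cl2 (10 mol%), AsPh3, Cs2CO3, DMF/THF/H2O, rt
Reagents that add atoms: none
Why: Hydroboration of the monosubstituted alkene (the silyl alkyne reacts far more slowly) and B-alkyl Suzuki–Miyaura coupling with the vinyl iodide, which proceeds with retention of alkene geometry and so gives the (Z)-C2=C3 alkene, while the epoxide should tolerate aqueous carbonate at room temperature.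

Step 15
Reactants: 22 seco epoxy enyne
Product: 24 macrocyclic (Z)-vinylsilane (6,11-bis-O-TBS-19-trimethylsilyl-eunicella-2,7(19)-diene-6,9,11-triol), via O-diethylboryl ether 23 (not isolated)
Conditions: Ni(cod)2 (30 mol%), PBu3 (60 mol%), Et3B (4 equiv), degassed THF, rt, 22 added by syringe pump to 0.005 M; aq. NH4Cl
Reagents that add atoms: none
Why: Proposed new method: zerovalent nickel (PBu3) should open the epoxide of 22 at its terminal carbon C8 by oxidative addition to an oxanickelacyclobutane, the tethered silyl alkyne then inserts into the Ni–C8 bond so that C8 is joined to C7, and ethyl transfer from Et3B to nickel, β-hydride elimination (ethene) and C–H reductive elimination place the hydrogen on C19 and leave the borinate 23, which the work-up hydrolyses to 24. The closest known reaction type is the nickel/phosphine/Et3B reductive coupling of alkynes with terminal epoxides, known between two molecules and for five- and six-membered rings, together with nickel-catalysed alkyne–aldehyde reductive macrocyclisation; closure of a ten-membered ring onto an epoxide has not been shown. The ten-membered carbocycle (C1 to C10) closes in the exo-dig mode at the alkyne (C19 stays outside the ring) and with endo opening of the epoxide (C8 and C9 both become ring atoms). No sp3 stereocentre is created: C9 is not touched and its oxygen appears as the free (9R) alcohol with the configuration fixed in step 7, while syn addition of C8 and H across the alkyne gives the (Z)-vinylsilane, whose geometry is erased in step 16. The step needs bond formation at C7 and not C19 (the silyl group steers carbon to the remote alkyne carbon), attack at C8 and not C9 (primary versus secondary carbon), and ring closure instead of oligomerisation (slow addition at high dilution, helped by the gauche cis-1,2 arrangement of the two arms on ring A and by the (Z)-C2=C3 alkene, which turn the chain ends toward each other). A two-electron nickel pathway is chosen on purpose, because a free radical at C8, as formed in halide-based reductive couplings, would be a 5-hexenyl radical with respect to C2=C3 and should close a five-membered ring instead.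

Step 16
Reactants: 24 macrocyclic vinylsilane
Product: 25 (1S,2Z,6R,9R,10S,11R,14R)-eunicella-2,7(19)-diene-6,9,11-triol
Conditions: Bu4NF (excess), THF, 65 °C
Reagents that add atoms: none
Why: Fluoride cleaves both silyl ethers, and the C6 alkoxide, which lies cis to silicon across C7=C19, should assist protodesilylation of the vinylsilane through a pentacoordinate silicate, giving the exocyclic methylene.

Step 17
Reactants: 25 triol
Product: 26 (1S,2Z,6R,9R,10S,11R,14R)-11-hydroxyeunicella-2,7(19)-diene-6,9-diyl diacetate (target)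
Conditions: Ac2O, pyridine, DMAP (cat.), CH2Cl2, 0 °C to rt
Reagents that add atoms: acetic anhydride, CC(=O)OC(C)=O
Why: Acylation under mild nucleophilic catalysis should esterify the two secondary alcohols (C6, C9) and leave the hindered tertiary C11 alcohol free.

Compound list
1 | (R)-(−)-α-phellandrene, (5R)-2-methyl-5-(propan-2-yl)cyclohexa-1,3-diene | C1=C[C@@H](C(C)C)CC=C1C | starting material
2 | methoxyacetyl chloride | COCC(Cl)=O | starting material
3 | methoxyketene | COC=C=O | intermediate (not isolated)
4 | 8-methoxy-2-methyl-5-(propan-2-yl)bicyclo[4.2.0]oct-2-en-7-one; cis-fused, four-membered ring anti to isopropyl; C7=O is the future C2, C8(OMe) the future C9 (epimers at C8) | COC1[C@@H]2[C@H](C1=O)[C@@H](C(C)C)CC=C2C | intermediate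
5 | 3-methoxy-4-methyl-7-(propan-2-yl)-3a,6,7,7a-tetrahydro-2-benzofuran-1(3H)-one; cis-fused (epimers at C3) | COC1[C@@H]2[C@H](C(=O)O1)[C@@H](C(C)C)CC=C2C | intermediate
6 | 4-hydroxy-3-methoxy-4-methyl-7-(propan-2-yl)hexahydro-2-benzofuran-1(3H)-one; OH cis to H3a (= H10) | COC1[C@@H]2[C@H](C(=O)O1)[C@@H](C(C)C)CC[C@@]2(C)O | intermediate
7 | tert-butyldimethylsilyl ether of 6 at the tertiary alcohol | COC1[C@@H]2[C@H](C(=O)O1)[C@@H](C(C)C)CC[C@@]2(C)O[Si](C)(C)C(C)(C)C | intermediate
8 | 4-[(tert-butyldimethylsilyl)oxy]-3-hydroxy-4-methyl-7-(propan-2-yl)hexahydro-2-benzofuran-1(3H)-one (epimers at C3) | OC1[C@@H]2[C@H](C(=O)O1)[C@@H](C(C)C)CC[C@@]2(C)O[Si](C)(C)C(C)(C)C | intermediate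
9 | 3-[(tert-butyldimethylsilyl)oxy]-2-ethenyl-3-methyl-6-(propan-2-yl)cyclohexane-1-carboxylic acid; vinyl and CO2H cis, both trans to isopropyl; silyloxy trans to vinyl | C=C[C@@H]1[C@H](C(O)=O)[C@@H](C(C)C)CC[C@@]1(C)O[Si](C)(C)C(C)(C)C | intermediate
10 | 4-[(tert-butyldimethylsilyl)oxy]-3-(iodomethyl)-4-methyl-7-(propan-2-yl)hexahydro-2-benzofuran-1(3H)-one; cis-fused, CH2I cis to H3a | IC[C@@H](OC1=O)[C@@H]2[C@H]1[C@@H](C(C)C)CC[C@@]2(C)O[Si](C)(C)C(C)(C)C | intermediate
11 | methyl 3-[(tert-butyldimethylsilyl)oxy]-3-methyl-2-[(2S)-oxiran-2-yl]-6-(propan-2-yl)cyclohexane-1-carboxylate | C1[C@@H](O1)[C@@H]2[C@H](C(=O)OC)[C@@H](C(C)C)CC[C@@]2(C)O[Si](C)(C)C(C)(C)C | intermediate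
12 | 3-[(tert-butyldimethylsilyl)oxy]-3-methyl-2-[(2S)-oxiran-2-yl]-6-(propan-2-yl)cyclohexane-1-carbaldehyde | C1[C@@H](O1)[C@@H]2[C@H](C=O)[C@@H](C(C)C)CC[C@@]2(C)O[Si](C)(C)C(C)(C)C | intermediate
13 | tert-butyl{[3-[(1Z)-2-iodoprop-1-en-1-yl]-1-methyl-2-[(2S)-oxiran-2-yl]-4-(propan-2-yl)cyclohexyl]oxy}dimethylsilane | C1[C@@H](O1)[C@@H]2[C@H](/C=C(/C)I)[C@@H](C(C)C)CC[C@@]2(C)O[Si](C)(C)C(C)(C)C | intermediate
14 | ethynyl(trimethyl)silane | C#C[Si](C)(C)C | starting material
15 | acrolein (prop-2-enal) | C=CC=O | starting material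
16 | lithium (trimethylsilyl)acetylide | [Li]C#C[Si](C)(C)C | intermediate (not isolated)
17 | lithium 5-(trimethylsilyl)pent-1-en-4-yn-3-olate (racemic) | C=CC(O[Li])C#C[Si](C)(C)C | intermediate (not isolated)
18 | rac-5-(trimethylsilyl)pent-1-en-4-yn-3-yl acetate | C=CC(OC(C)=O)C#C[Si](C)(C)C | intermediate
19 | (3R)-5-(trimethylsilyl)pent-1-en-4-yn-3-ol | C=C[C@H](C#C[Si](C)(C)C)O | intermediate
20 | (3R)-3-[(tert-butyldimethylsilyl)oxy]-5-(trimethylsilyl)pent-1-en-4-yne | C=C[C@H](C#C[Si](C)(C)C)O[Si](C)(C)C(C)(C)C | intermediate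
21 | 9-[(3R)-3-[(tert-butyldimethylsilyl)oxy]-5-(trimethylsilyl)pent-4-yn-1-yl]-9-borabicyclo[3.3.1]nonane | C(C[C@H](C#C[Si](C)(C)C)O[Si](C)(C)C(C)(C)C)B1C2CCCC1CCC2 | intermediate (not isolated)
22 | seco epoxy enyne: 13 with iodine replaced by the (3R)-3-[(tert-butyldimethylsilyl)oxy]-5-(trimethylsilyl)pent-4-yn-1-yl group (C4–C7, C19) | C1[C@@H](O1)[C@@H]2[C@H](/C=C(/C)CC[C@H](C#C[Si](C)(C)C)O[Si](C)(C)C(C)(C)C)[C@@H](C(C)C)CC[C@@]2(C)O[Si](C)(C)C(C)(C)C | intermediate
23 | C9 O-diethylboryl ether of 24 | C[Si](C)(C)/C=C1/C[C@@H](OB(CC)CC)[C@@H]2[C@H](/C=C(/C)CC[C@H]1O[Si](C)(C)C(C)(C)C)[C@@H](C(C)C)CC[C@@]2(C)O[Si](C)(C)C(C)(C)C | intermediate (not isolated)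
24 | (2Z,7(19)Z)-6,11-bis-O-(tert-butyldimethylsilyl)-19-(trimethylsilyl)eunicella-2,7(19)-diene-6,9,11-triol | C[Si](C)(C)/C=C1/C[C@@H](O)[C@@H]2[C@H](/C=C(/C)CC[C@H]1O[Si](C)(C)C(C)(C)C)[C@@H](C(C)C)CC[C@@]2(C)O[Si](C)(C)C(C)(C)C | intermediate
25 | (1S,2Z,6R,9R,10S,11R,14R)-eunicella-2,7(19)-diene-6,9,11-triol | C=C1C[C@@H](O)[C@@H]2[C@H](/C=C(/C)CC[C@H]1O)[C@@H](C(C)C)CC[C@@]2(C)O | intermediate
26 | (1S,2Z,6R,9R,10S,11R,14R)-11-hydroxyeunicella-2,7(19)-diene-6,9-diyl diacetate | C=C1C[C@@H](OC(C)=O)[C@@H]2[C@H](/C=C(/C)CC[C@H]1OC(C)=O)[C@@H](C(C)C)CC[C@@]2(C)O | target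

Total step count: 17. Longest linear sequence: 14 steps (steps 1 to 10 and 14 to 17); steps 11 to 13 make the side-chain piece.

Steps most likely to fail

Step 15 (Proposed new method). What may go wrong: oligomerisation in place of ring closure, carbon–carbon bond formation at the silylated alkyne carbon, or nickel-induced isomerisation of the epoxide before the alkyne inserts. The fallback uses known reactions only, sets out from 20 and 13 and comes back at 25. The alkyne of 20 would be freed with K2CO3 in MeOH to give the terminal alkyne F1. Cis-bromoboration with B-bromo-9-BBN would give the alkenylborane F2, and protonolysis with AcOH the 2-bromodiene F3. Bromine–lithium exchange (t-BuLi, Et2O, −78 °C) would give the alkenyllithium F4, which with BF3·OEt2 at −78 °C opens the epoxide of 13 at C8. The C7–C8 bond is thus made between two molecules by a polar epoxide opening, giving the seco alcohol F5. 9-BBN would then add to the monosubstituted alkene to give the borane F6, and an intramolecular B-alkyl Suzuki–Miyaura coupling (Pd(dppf)Cl2, AsPh3, Cs2CO3, DMF/THF/H2O, high dilution) would close the ten-membered ring at C3–C4 to give the macrocycle F7. Its two silyl ethers are cleaved with Bu4NF to give 25.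

Step 10. What may go wrong: low conversion of the hindered aldehyde with the unstable iodo-ylide, erosion of the Z geometry, or opening of the epoxide by iodide. The fallback sets out from 12 and comes back at 22. Ramirez dibromo-olefination (CBr4, PPh3, Et3N, CH2Cl2, 0 °C) would give the 1,1-dibromoalkene F8. A trans-selective Negishi methylation (MeZnCl, Pd(PPh3)4, THF, rt) should replace the bromine trans to C1 and give the (Z)-2-bromoalkene F9. F9 would take the place of 13 in the coupling with borane 21 (Pd(dppf)Cl2, Cs2CO3, DMF/THF/H2O, 50 °C) to give 22.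

Step 3. What may go wrong: poor facial selectivity when oxygen traps the planar C11 radical, or reduction of the radical to the alkane. The fallback sets out from 5 and comes back at 6. Epoxidation with m-CPBA (NaHCO3, CH2Cl2, 0 °C) on the convex face would give the epoxide F10. Phenylselenide anion (PhSeSePh, NaBH4, EtOH) should open it at the secondary carbon C12 to give the hydroxy selenide F11, whose carbon–selenium bond is reduced with Bu3SnH/AIBN (toluene, 80 °C) to give 6.

Further compounds
F1 | step 15 | (3R)-3-[(tert-butyldimethylsilyl)oxy]pent-1-en-4-yne | C=C[C@H](C#C)O[Si](C)(C)C(C)(C)C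
F2 | step 15 | 9-[(1Z,3R)-2-bromo-3-[(tert-butyldimethylsilyl)oxy]penta-1,4-dien-1-yl]-9-borabicyclo[3.3.1]nonane | C=C[C@H](/C(Br)=C/B1C2CCCC1CCC2)O[Si](C)(C)C(C)(C)C
F3 | step 15 | (3R)-2-bromo-3-[(tert-butyldimethylsilyl)oxy]penta-1,4-diene | C=C[C@H](C(Br)=C)O[Si](C)(C)C(C)(C)C
F4 | step 15 | [(3R)-3-[(tert-butyldimethylsilyl)oxy]penta-1,4-dien-2-yl]lithium | C=C[C@H](C([Li])=C)O[Si](C)(C)C(C)(C)C
F5 | step 15 | seco alcohol: ring A of 13 with the epoxide opened at C8 by C7 of the diene (C9–OH free, vinyl iodide kept) | C=C([C@@H](C=C)O[Si](C)(C)C(C)(C)C)C[C@@H](O)[C@@H]1[C@H](/C=C(/C)I)[C@@H](C(C)C)CC[C@@]1(C)O[Si](C)(C)C(C)(C)C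
F6 | step 15 | 9-BBN adduct of F5 at C4 | C=C([C@@H](CCB1C2CCCC1CCC2)O[Si](C)(C)C(C)(C)C)C[C@@H](O)[C@@H]3[C@H](/C=C(/C)I)[C@@H](C(C)C)CC[C@@]3(C)O[Si](C)(C)C(C)(C)C
F7 | step 15 | 6,11-bis-O-(tert-butyldimethylsilyl) ether of 25 | C=C1C[C@@H](O)[C@@H]2[C@H](/C=C(/C)CC[C@H]1O[Si](C)(C)C(C)(C)C)[C@@H](C(C)C)CC[C@@]2(C)O[Si](C)(C)C(C)(C)C
F8 | step 10 | tert-butyl{[3-(2,2-dibromoethenyl)-1-methyl-2-[(2S)-oxiran-2-yl]-4-(propan-2-yl)cyclohexyl]oxy}dimethylsilane | C1[C@@H](O1)[C@@H]2[C@H](C=C(Br)Br)[C@@H](C(C)C)CC[C@@]2(C)O[Si](C)(C)C(C)(C)C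
F9 | step 10 | tert-butyl{[3-[(1Z)-2-bromoprop-1-en-1-yl]-1-methyl-2-[(2S)-oxiran-2-yl]-4-(propan-2-yl)cyclohexyl]oxy}dimethylsilane | C1[C@@H](O1)[C@@H]2[C@H](/C=C(/C)Br)[C@@H](C(C)C)CC[C@@]2(C)O[Si](C)(C)C(C)(C)C
F10 | step 3 | 11,12-epoxide of 5 (oxygen on the face of H10) | COC1[C@@H]2[C@H](C(=O)O1)[C@@H](C(C)C)C[C@H]3O[C@@]23C
F11 | step 3 | 12-(phenylselanyl) derivative of 6 (selenium trans to the C11 hydroxyl) | COC1[C@@H]2[C@H](C(=O)O1)[C@@H](C(C)C)C[C@H]([Se]c3ccccc3)[C@@]2(C)O
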